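3 numbers were asked of me, and I judged that what separates them is how many lifetimes the double product lives through in reagent that outlasts the substrate.

| flask | substrate | reagent | remark | time |
|---|---|---|---|---|
| cedar | 5 mM | 3.5 mM | run made earlier |  |
| maple | 5 mM | 15 mM | run made earlier |  |
| noon | 5.0 mM | 2.50 mM |  | 2.0 h |
| autumn | 5.0 mM | 6.00 mM |  | 2.0 h |
| summer | 5.0 mM | 10.0 mM |  | 2.0 h |

| run | time / min | double product / % | mono adduct / % |
|---|---|---|---|
| cedar | 5.00 | 9.6 | 12.9 |
| cedar | 15.0 | 10.5 | 6.2 |
| cedar | 30.0 | 9.6 | 6.7 |
| cedar | 40.0 | 9.0 | 6.5 |
| cedar | 60.0 | 8.2 | 7.8 |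
| maple | 5.00 | 8.7 | 3.0 |
| maple | 15.0 | 0 | 0 |
| maple | 30.0 | 1.3 | 0 |
| maple | 40.0 | 0 | 0 |
| maple | 60.0 | 0.9 | 2.1 |

(each reading ± 1 percentage point)

- final double product, as a percentage of the substrate charged, for each flask in turn (noon, autumn, summer)



Maple gave the yardstick. Its double product read 8.7 % at 5.00 min and 0 % at 15.0 min. A zero reading can hide one scatter, so I bounded the decay:

4.62 min = time between the readings / ln(first reading / scatter)

This is the maple lifetime ceiling: the longest pseudo-first-order lifetime of the double product that those readings allow, within one scatter.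

My objection was that maple's reagent had already fallen below its charge by then. Scaling the ceiling from the full charge, inversely with reagent, therefore keeps it a ceiling, provided the loss is first order in reagent, which I assumed.

In cedar the double product read 2.3 percentage points lower at 60.0 min than at 15.0 min, and with a scatter of 1 point on each reading I set that fall aside. For noon I scaled cedar's 10.5 % by the square of the reagent, assuming two additions, and got 5.36 %.

The same square gives 30.9 % for autumn, but maple shows that the double product itself is consumed. I therefore placed autumn between that and cedar's 10.5 %, nearer cedar.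

For summer I guessed that 1.00 mM of reagent survives and started from cedar's 10.5 %, and the guess is the weak point:

lifetime ceiling = 69.3 min, so at least 1.73 lifetimes, leaving at most 1.86 %

The forecast gave 4 %, 7 % and 4 %, holding that "excess reagent over-reacts them".

The flasks gave 5.13 %, 12.1 % and 0.0177 %.

    reagent + double product → tris adduct + by-product (k = 1.70 M⁻¹ s⁻¹)
    reagent + mono adduct → double product + by-product (k = 1.80 M⁻¹ s⁻¹)
    substrate + mono adduct → side product A (k = 2.30 M⁻¹ s⁻¹)
    substrate + by-product → side product B (k = 1.30 M⁻¹ s⁻¹)
    substrate + reagent → mono adduct + by-product (k = 2.10 M⁻¹ s⁻¹)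

Summer kept 5.8 % of its reagent at 2.00 h, which is 0.577 mM. At that level the ceiling is 120 min. Its double product fell from 0.449 % at 1.00 h to 0.0177 % at 2.00 h, a lifetime of 18.6 min, shorter than the ceiling. In autumn, 0.0601 % of the reagent charge remained at 1.00 h, which puts the ceiling at 19200 min, and its double product stood at 12.1 % then and 12.1 % at 2.00 h.

(The numbers in the tables were generated by integration with made-up constants; the scatter is artificial.)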